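Late in a run, the starting material that has left the solution has taken one of two exits, target or side product, so the split between those exits keeps the books of the charge.

    starting material + reagent → target (k1 = 0.0195 L mol⁻¹ s⁻¹, Ea1 = 63.0 kJ mol⁻¹)
    starting material → side product (k2 = 0.0916 s⁻¹, Ea2 = 79.0 kJ mol⁻¹)
    solid substrate ⇌ starting material, rate k3*(cs3 - [starting material]) while solid is left; crystals form when [starting material] > cs3 (cs3 = 0.16 M, k3 = 0.0483 s⁻¹)
    (constants at 25 °C)

common to all: solid substrate 0.75 M; reagent 1.50 M (in portions, 4); time 5.0 min

| flask | temperature | remark |
|---|---|---|
| north-west | 25 °C | the portions of reagent follow each other after 25 s, the first at the start |
| south | 5 °C | the portions of reagent follow each other after 25 s, the first at the start |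

- solid, in amounts per volume of the solution: solid substrate
- all constants are for 25 °C and move with temperature by the activation energies
- at the start none of the solid substrate is in solution
- what has only dissolved of solid substrate counts as not reacted

* which flask leads in amount of target, in percent of the solid substrate charged ("all alike" within 1.5 percentage points) (north-west / south / all alike)
* how much target is there at the end, in percent of the solid substrate charged: north-west
* how much target is there at the end, in percent of the solid substrate charged: south

The solid substrate is the limiting reagent, at 0.75 M against 1.50 M of reagent. Its ledger has four entries: solid left, starting material in solution, target and side product. Both exits draw on the same c(starting material), which therefore cancels from their ratio. With c(reagent) held at its mean, integrating one exit against the other gives a closed form: target equals turnover times the branching share, or selectivity, which is the target rate constant times mean c(reagent), over that product plus the side rate constant.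

In south the constants fall to 0.00314 L mol⁻¹ s⁻¹ and 0.00926 s⁻¹, while the dissolution coefficient, for which no activation energy is given, is kept at 0.0483 s⁻¹. Counting the portions as added and none of the reagent as used, mean c(reagent) over the run is 1.31 M. A first pass by hand gives 0.155 M of target, and taking half of that from mean c(reagent) leaves 1.24 M. Dissolving then balances the exits at a plateau c(starting material) of 0.126 M. Held over the whole run, that plateau gives a turnover of 0.496 M, and the branching share is 29.5%.

The south ledger, in percent of the charge, reads: target 19.5%, side product 46.6%, dissolved 16.8%, and solid as the rest, 17.1%.

In north-west, with reagent first taken at 0.750 M, the plateau is 0.0500 M. The solid then lasts about 141 s, so the target entry is simply the share. Mean reagent over that time is 1.10 M, which gives a first share of 19.0%. Allowing for the reagent used gives 18.0%. This reckoning puts south ahead by 1.5 percentage points, level with the margin of 1.5 points, too close to call by hand.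

The forecast says all alike, with 19% for north-west and 19.3% for south: “a rough quasi-steady estimate puts both flasks near 19%”.

The simulation gives all alike, with 18.6% in north-west and 19.2% in south. South ends with 19.2% target and 44.0% side product, so target is 30.4% of what has reacted, against a reckoned share of 29.5%. A neighbouring flask, south with 1.9 M of solid substrate, still holds 68.5% of its charge as solid at the end. The same plateau, turnover and share, divided by the larger charge, give 7.70% target, and that flask gives 7.58%.

All constants are invented; the rest is arithmetic.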